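Over 2.0 d the flask runs down a ladder of times, and one concentration, c_even, is carried through it. The first hours are the ones to watch.

| setting | cedar | elm | larch | flask |
|---|---|---|---|---|
| starting material | 0.050 M | 0.050 M | 0.025 M | 0.050 M |
| protic impurity | 1.4 mM | 2.2 mM | 1 mM | 1.00 mM |
| remark | run made earlier | run made earlier | run made earlier |  |
| time |  |  |  | 2.0 d |

| run | time / h | ring / % |
|---|---|---|
| cedar | 0.417 | 17 |
| cedar | 1.33 | 24 |
| cedar | 4.00 | 15 |
| cedar | 12.0 | 0 |
| cedar | 40.0 | 3 |
| elm | 0.417 | 16 |
| elm | 1.33 | 21 |
| elm | 4.00 | 13 |
| elm | 12.0 | 1 |
| elm | 40.0 | 1 |
| larch | 0.417 | 19 |
| larch | 1.33 | 32 |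
| larch | 4.00 | 18 |
| larch | 12.0 | 1 |
| larch | 40.0 | 1 |

(standard deviation of a reading: 1.5 percentage points)

- percent here means starting material units held: one open dimer counts as two
- the numbers in the tables scatter by 1.5 percentage points (one standard deviation)
- steps under discussion: starting material -> ring; 2 starting material -> open dimer; starting material + protic impurity -> quenched substrate; ring -> over-reaction product

1. the moment within 2.0 d at which there is most ring
2. the amount of ring, in percent of the starting material charged, at that time
3. earliest time at which at least nineteen twentieths of that best amount are there
4. latest time at which they still are, in d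

1. Ring closure uses starting material in proportion to c(starting material), and dimerisation in proportion to its square. The even concentration, at which both use it equally fast, is the zero of the scale. It is tried at larch's charge: c_even = 0.0250 M.

2. With x = charge/c_even and the impurity left aside, the two steps integrate to F = ln(1 + x)/x, the share of the charge that closes to ring. F for larch over F for cedar is 1.26. Ring readings summed up to 4.00 h, larch against the mean of cedar and elm, give 1.30. The scatter of 1.5 percentage points leaves room around the trial value.

3. First rung: larch's first reading gives a closure time near 2.19 h. In the flask, x = 2.00, so dimerisation's time is about half of that, 1.10 h, and it starts ahead.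

4. Next rung: larch's fall after 4.00 h reads a ring life of 2.77 h, longer than closure. That life is rough, since the reading of 1 % in it carries a scatter of 1.5 points. Cedar was charged with the flask's 0.050 M of starting material, so this reckoning expects the flask's peak near cedar's highest reading, 24 % at 1.33 h.

5. Last rung: because 2.0 d is far longer than the ring life, the flask should end with F = 54.9 % as over-reaction product. The flask's impurity charge is 2.00 % of the starting material.

6. The forecast gives 25.5 % at 0.065 d, with a band from 1.05 h to 0.1 d, holding that “dimerisation (second order) is the main loss”. Its peak stands later than this reckoning's.

The flask peaks at 0.0553 d with 26.1 % of ring, and the band runs from 0.906 h to 0.0781 d.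

    starting material → ring (k = 0.0110 min⁻¹)
    2 starting material → open dimer (k = 0.220 M⁻¹ min⁻¹)
    starting material + protic impurity → quenched substrate (k = 0.360 M⁻¹ min⁻¹)
    ring → over-reaction product (k = 0.00800 min⁻¹)

The forecast's peak time is 1.18 times the flask's. At the best time, 0.0553 d, open dimer already holds 41.7 %. F = 54.9 % stands against 54.3 % of over-reaction product in the flask at 2.00 d. The neighbour charged with 0.12 M has x = 4.80, so F = 36.6 %, and it ends with 36.4 % of over-reaction product.

The data are calculated for substances that don't exist; the scatter is artificial.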